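(The earlier runs and the new flask are calculated with made-up constants.)

The meeting opened on a ratio: the first member proposed dividing the logarithmic loss of X per minute by the summed concentration of L and E, since the candidate steps have X reacting with both, which makes X pseudo-first-order in that sum. Each E made replaces an L, so the sum falls by the Z formed.

| setting | eta | zeta | theta | flask |
|---|---|---|---|---|
| X | 0.10 M | 0.15 M | 0.20 M | 0.20 M |
| L | 0.24 M | 0.24 M | 0.24 M | 0.240 M |
| J | 0.60 M | 0.60 M | 0.30 M | 0.600 M |
| remark | run made earlier | run made earlier | run made earlier |  |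
| time |  |  |  | 15 min |
- eta (time / min: X / %, E / %): 1.00: 79.9, 18.4; 3.00: 51.8, 40.4; 6.00: 27.1, 55.0; 8.00: 17.8, 60.4; 12.0: 8.3, 66.0
- zeta (time / min: X / %, E / %): 1.00: 80.3, 17.2; 3.00: 52.7, 36.5; 6.00: 28.2, 48.0; 8.00: 19.3, 51.7; 12.0: 8.4, 54.5
- theta (time / min: X / %, E / %): 1.00: 80.6, 16.1; 3.00: 53.7, 32.9; 6.00: 30.2, 41.1; 8.00: 20.7, 43.2; 12.0: 10.2, 45.0

(scatter of a reading: 0.3 percentage points)
- a species is counted by the X in it: one Z counts as two
- candidate steps: D + J <-> G; L + D <-> Q; X + L -> D + E; X + E -> Z
- the earlier runs do not show how much of L is bound; that part of a forecast is a guess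
- part of the X that has reacted at 15 min
- share of the unused L that is free and not bound as Q, at 15 min

The first member read the eta run, where the sum is still near the charged L: X falls to 79.9% in 1.00 min, and with 0.24 M of L the ratio is 0.0156 M⁻¹ s⁻¹. The second member took the theta run, which matches this flask in X and L. Between 8.00 min and 12.0 min X decays at 0.177 min⁻¹, with a mean sum of 0.200 M, so the ratio, named the pool constant, reads 0.0148 M⁻¹ s⁻¹. The two readings lie close, and the meeting took L and E to remove X about alike.

The third member objected that theta has 0.30 M of J against 0.600 M in this flask; the meeting assumed J leaves X unaffected. Continuing from theta's 10.2% at 12.0 min, with the sum then 0.195 M, the members reckoned X at 6.07% for this flask at 15 min, so 93.9% reacted. The bound share of L stayed a guess.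

The forecast gave 94% reacted and 93% free, the latter “loosely determined”. This flask gives 94.0% reacted and 99.9% free.

    D + J ⇌ G (K = 87000 M⁻¹, k = 2.27 M⁻¹ s⁻¹)
    L + D ⇌ Q, settled at all times (K = 60.0 M⁻¹)
    X + L → D + E (k = 0.0156 M⁻¹ s⁻¹)
    X + E → Z (k = 0.0139 M⁻¹ s⁻¹)

The neighbouring flask is charged with 0.096 M of L, 0.480 equiv against X, its other charges and time as in this flask. Its Z at 15.0 min, 45.5% of the X charged, leaves a sum of 0.0505 M, so the mean of start and end is 0.0732 M. The pool constant then gives X as 37.7% of its charge. In that neighbouring flask X stands at 38.1% at 15.0 min.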